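The beta flask holds 200 J per Z charged at 22 min, a count we can set against the other flasks of E + Q → J, catalysed by Z.

| flask | E | Q | Z | time |
|---|---|---|---|---|
| beta | 0.500 M | 0.500 M | 0.00100 M |  |
| zeta | 0.500 M | 1.50 M | 0.00100 M |  |
| gamma | 0.750 M | 0.500 M | 0.00100 M |  |
| theta | 0.500 M | 0.500 M | 2.50 × 10⁻⁴ M | 22 min |

| run | time / min | [J] / M |
|---|---|---|
| beta run | 0.98 | 0.047 |
| beta run | 3.0 | 0.092 |
| beta run | 5.7 | 0.130 |
| beta run | 9.0 | 0.154 |
| beta run | 13 | 0.172 |
| beta run | 17 | 0.189 |
| beta run | 22 | 0.200 |
| zeta run | 0.98 | 0.093 |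
| zeta run | 3.0 | 0.222 |
| zeta run | 5.7 | 0.303 |
| zeta run | 9.0 | 0.351 |
| zeta run | 13 | 0.378 |
| zeta run | 17 | 0.401 |
| zeta run | 22 | 0.406 |
| gamma run | 0.98 | 0.051 |
| gamma run | 3.0 | 0.130 |
| gamma run | 5.7 | 0.179 |
| gamma run | 9.0 | 0.213 |
| gamma run | 13 | 0.234 |
| gamma run | 17 | 0.244 |
| gamma run | 22 | 0.254 |

(each reading ± 0.004 M)

* the power of [E] that the first rate follows, about the charge of the beta run; measure it at two percent of E made into J (one fixed amount of J, the same in the runs compared)
* the power of [Q] that the first rate follows, about the charge of the beta run; measure it at two percent of E made into J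
* J in the theta run at 22 min, as a share of the E charged

- Overall: E + Q -> J, with Z as catalyst.
- Constant volume, constant temperature.
- An order is taken over about fifteen percent of the charge, up and down.

We try two ways of carrying beta's result to another flask. The first treats that count as a fixed allowance for each Z charged. Zeta has the same Z charge but reaches 406 J per Z charged, twice beta's count and more than an allowance permits, so this way cheats. For theta it would give 10.0%.

The second way assumes rate = k[E][Q], with k free to change over time and E and Q lost to J alone. In beta, where the charges are equal, we take the reciprocal of [E] left minus the reciprocal of [E] charged. At 22 min that reads 1.33 M⁻¹. This is our clock S, the integral of k over time. With unequal charges, S is the logarithm of [Q]/[E] now over [Q]/[E] at the charge, divided by the difference of the charges. Zeta, with its Q tripled, reads 1.36 M⁻¹, and beta's scatter is about 0.0444 M⁻¹, so these two agree. Gamma reads 1.18 M⁻¹, somewhat low. We therefore commit to orders of 1 in E and in Q.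

Beta, zeta and gamma share one Z charge, so scaling S with Z is our assumption. Theta has a quarter of beta's Z, which puts its clock at 0.333 M⁻¹ and its yield at 14.3%.

The forecast gives orders of 0.95 for E and 0.95 for Q, and 14.5% for theta, within 12.5% to 19%. Its ground is that “the rate looks first order in E and Q, with the catalyst dying”.

The simulation gives orders of 1.0 and 1.0, and theta holds 29.9% at 22 min, 15 percentage points above the forecast.

    2 Z ⇌ Z2, settled at all times (1760 M⁻¹)
    Z + E + Q → J + Z (243.6 M⁻² min⁻¹)
    E + Q → J (0.06960 M⁻¹ min⁻¹)
    Q → Qa (0.1002 min⁻¹)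

The scheme has a step without Z, with constant 0.0696 M⁻¹ min⁻¹. On the clock, theta's yield reads 0.855 M⁻¹, which is 0.643 of beta's reading for 0.250 of its Z. Zeta's clock at its half mark, 3.64 min, reads 0.511 M⁻¹, between beta's 0.451 M⁻¹ at 3.0 min and 0.703 M⁻¹ at 5.7 min.

(The readings are simulated for substances that don't exist; scatter was added.)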